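The route opens both carbocycles at once through an intramolecular Diels–Alder disconnection. The key step exploits the cis-fused decalin in which the C4 methyl, C5 methyl and C10 oxygen are syn: ring B (C10, C1–C5) is the cycloadduct ring and ring A (C5–C10) the tether ring. In one operation an open-chain trienone should form C3–C4 and C5–C10, both rings and the C4, C5 and C10 stereocentres, steered by the C9 silyl ether that comes from D-glutamic acid. The precursor is an undecatrienone with an (E)-2-methylbut-2-enoyl dienophile, a C9 TBS ether and a (Z)-1-triethylsilyloxy diene, made regiospecifically from an allyl ketone.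

Key step: step 8

Remark: locants C1–C10 are those of the decalin core of the target (ring B = C10, C1, C2, C3, C4, C5; ring A = C5, C6, C7, C8, C9, C10); β is the face of the C5 methyl group, α the opposite face.

Step 1
Reactants: 1 D-glutamic acid
Product: 2 (R)-5-oxotetrahydrofuran-2-carboxylic acid
Conditions: NaNO2, 2 M HCl, H2O, 0 °C to rt
Reagents that add atoms: none
Why: Diazotisation of the α-amino acid proceeds by double inversion through an α-lactone, so the C9 oxygen is installed with net retention while the γ-carboxyl closes the γ-lactone (deaminative lactonisation).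

Step 2
Reactants: 2 (R)-5-oxotetrahydrofuran-2-carboxylic acid
Product: 4 (R)-N-methoxy-N-methyl-5-oxotetrahydrofuran-2-carboxamide, via acyl imidazolide 3 (not isolated)
Conditions: 1,1'-carbonyldiimidazole, CH2Cl2, rt; then MeNH(OMe)·HCl, rt
Reagents that add atoms: N,O-dimethylhydroxylamine hydrochloride, CNOC.Cl
Why: Activation of the free acid as its acyl imidazolide and aminolysis give the N-methoxy-N-methylamide (carbonyldiimidazole amidation) without touching the lactone or the C9 centre.

Step 3
Reactants: 4 (R)-N-methoxy-N-methyl-5-oxotetrahydrofuran-2-carboxamide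
Product: 5 (R)-2-hydroxy-N-methoxy-N-methyl-5-(morpholin-4-yl)-5-oxopentanamide
Conditions: morpholine, AlMe3, CH2Cl2, 0 °C to rt; aqueous potassium sodium tartrate
Reagents that add atoms: morpholine, C1COCCN1
Why: The dimethylaluminium amide made from AlMe3 and morpholine opens the γ-lactone by acyl substitution (aluminium amide aminolysis of a lactone), which frees the C9 hydroxyl and turns C6 into a morpholine amide that is sluggish toward Grignard reagents, while amides such as the one at C10 are inert to this reagent.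

Step 4
Reactants: 5 (R)-2-hydroxy-N-methoxy-N-methyl-5-(morpholin-4-yl)-5-oxopentanamide
Product: 6 (R)-2-(tert-butyldimethylsilyloxy)-N-methoxy-N-methyl-5-(morpholin-4-yl)-5-oxopentanamide
Conditions: TBSCl, imidazole, DMF, rt
Reagents that add atoms: tert-butyldimethylsilyl chloride, CC(C)(C)[Si](C)(C)Cl
Why: Imidazole-promoted O-silylation of the secondary α-hydroxy amide breaks no bond to C9 and blocks relactonisation.

Step 5
Reactants: 6 (R)-2-(tert-butyldimethylsilyloxy)-N-methoxy-N-methyl-5-(morpholin-4-yl)-5-oxopentanamide; 7 allylmagnesium bromide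
Product: 8 (R)-4-(tert-butyldimethylsilyloxy)-1-(morpholin-4-yl)oct-7-ene-1,5-dione
Conditions: THF, −78 °C; inverse quench into cold aqueous NH4Cl
Reagents that add atoms: none
Why: The N-methoxy-N-methylamide, activated by its α-oxygen, should take up one allyl group at −78 °C to give a stable chelated adduct that releases the β,γ-unsaturated ketone only on cold quench (Weinreb ketone synthesis), whereas the unactivated morpholine amide should not react at this temperature.

Step 6
Reactants: 8 (R)-4-(tert-butyldimethylsilyloxy)-1-(morpholin-4-yl)oct-7-ene-1,5-dione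
Product: 9 (4R,5Z)-4-(tert-butyldimethylsilyloxy)-1-(morpholin-4-yl)-5-(triethylsilyloxy)octa-5,7-dien-1-one
Conditions: Et3SiOTf, Et3N, CH2Cl2, −78 °C
Reagents that add atoms: triethylsilyl trifluoromethanesulfonate, CC[Si](CC)(CC)OS(=O)(=O)C(F)(F)F
Why: Soft enolisation removes a C1 hydrogen, which is both α to the ketone and allylic, far faster than the C9 methine, so the conjugated dienol ether should form regiospecifically without risk to C9, and the vinyl group settles trans to the bulky C9 substituent and hence cis to oxygen, giving the (Z)-enol ether.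

Step 7
Reactants: 9 (4R,5Z)-4-(tert-butyldimethylsilyloxy)-1-(morpholin-4-yl)-5-(triethylsilyloxy)octa-5,7-dien-1-one; 10 (E)-2-bromobut-2-ene
Product: 12 (2E,7R,8Z)-7-(tert-butyldimethylsilyloxy)-3-methyl-8-(triethylsilyloxy)undeca-2,8,10-trien-4-one, via butenyllithium 11 (not isolated)
Conditions: t-BuLi (2 equiv per 10), Et2O, −78 °C; then 9, THF, −78 to −40 °C; pH 7 buffer (NaH2PO4/Na2HPO4)
Reagents that add atoms: none
Why: Bromine–lithium exchange retains the alkene geometry and the alkenyllithium adds to the morpholine amide to give a tetrahedral adduct that releases the (E)-enone only on work-up (ketone synthesis from a morpholine amide), the silyl dienol ether being inert to organolithiums.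

Step 8
Reactants: 12 (2E,7R,8Z)-7-(tert-butyldimethylsilyloxy)-3-methyl-8-(triethylsilyloxy)undeca-2,8,10-trien-4-one
Product: 13 (4S,5R,9R,10R)-9-(tert-butyldimethylsilyloxy)-4,5-dimethyl-10-(triethylsilyloxy)-cis-decal-1-en-6-one
Conditions: Me2AlCl (1.2 equiv), CH2Cl2, −78 to −30 °C; Et3N, then aqueous potassium sodium tartrate
Reagents that add atoms: none
Why: Me2AlCl binds the enone carbonyl and should trigger a concerted but asynchronous normal-demand intramolecular [4+2] cycloaddition in which C3, the unsubstituted and most nucleophilic diene terminus, bonds to the enone β-carbon C4 ahead of the C5–C10 bond. The closest known reaction type is the Lewis-acid-promoted intramolecular Diels–Alder reaction of 1,7,9-decatrien-3-ones to cis-fused octalones. Ring B closes as the six-membered cycloadduct ring that holds both new σ-bonds, and ring A closes through the C5–C10 bond alone as a chair-like six-membered annulation of the four-atom tether (6-exo with respect to the C10=C1 bond). C4 and C5 follow from suprafacial addition to the (E)-enone (methyl groups cis), C10 relative to C5 from the endo position of the tether carbonyl together with the (Z)-enol ether geometry (triethylsilyloxy inside, hence cis to the exo C5 methyl, with cis ring fusion), and the absolute sense from C9, whose silyloxy group stands equatorial on the forming ring A and anti to the incoming dienophile, so that C9–O ends anti to C10–O. The step needs endo over exo selectivity (cis over trans fusion) and one diene face; the first should be secured by the complexed tether carbonyl, the second by the clash that an axial C9 substituent would suffer with the C5 methyl and the inside silyloxy group.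

Step 9
Reactants: 13 (4S,5R,9R,10R)-9-(tert-butyldimethylsilyloxy)-4,5-dimethyl-10-(triethylsilyloxy)-cis-decal-1-en-6-one
Product: 14 (4R,5R,9R,10R)-9-(tert-butyldimethylsilyloxy)-4,5-dimethyl-10-(triethylsilyloxy)-cis-decal-1-ene-3,6-dione
Conditions: Rh2(cap)4 (dirhodium tetracaprolactamate, 1 mol %), t-BuOOH (70% aq), K2CO3 (0.5 equiv), CH2Cl2, rt
Reagents that add atoms: tert-butyl hydroperoxide, CC(C)(C)OO
Why: Dirhodium-catalysed allylic oxidation with tert-butyl hydroperoxide abstracts a C3 hydrogen, the only allylic C–H of the alkene, and the peroxyl radical should be captured at C3 in preference to the neopentylic C1 terminus, so that collapse of the mixed peroxide gives the 1-en-3-one.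

Step 10
Reactants: 14 (4R,5R,9R,10R)-9-(tert-butyldimethylsilyloxy)-4,5-dimethyl-10-(triethylsilyloxy)-cis-decal-1-ene-3,6-dione
Product: 15 (4R,5R,9R,10R)-9-(tert-butyldimethylsilyloxy)-4,5-dimethyl-10-(triethylsilyloxy)-cis-decalin-3,6-dione
Conditions: H2 (1 atm), 10% Pd/C, EtOAc, rt
Reagents that add atoms: none
Why: Heterogeneous catalytic hydrogenation saturates the disubstituted enone double bond without creating a stereocentre and leaves the ketones and silyl ethers untouched.

Step 11
Reactants: 15 (4R,5R,9R,10R)-9-(tert-butyldimethylsilyloxy)-4,5-dimethyl-10-(triethylsilyloxy)-cis-decalin-3,6-dione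
Product: 17 (3S,4R,5R,9R,10R)-3-acetoxy-9-(tert-butyldimethylsilyloxy)-4,5-dimethyl-10-(triethylsilyloxy)-cis-decalin-6-one, via lithium alkoxide 16 (not isolated)
Conditions: LiBH(s-Bu)3 (L-Selectride, 1.15 equiv), THF, −78 °C; then Ac2O, DMAP, −78 °C to rt
Reagents that add atoms: acetic anhydride, CC(=O)OC(C)=O
Why: The bulky trialkylborohydride should reduce the C3 ketone, which has one α-substituent, much faster than the C6 ketone flanked by quaternary C5, and it should attack from the α-face opposite the C4 and C5 methyl groups (equatorial attack, axial delivery being blocked by the axial C5 methyl in the chair that keeps the two vicinal silyloxy groups anti), giving the 3β-alkoxide, which is acetylated in the same flask.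

Step 12
Reactants: 17 (3S,4R,5R,9R,10R)-3-acetoxy-9-(tert-butyldimethylsilyloxy)-4,5-dimethyl-10-(triethylsilyloxy)-cis-decalin-6-one
Product: 19 (3S,4R,5R,9R,10R)-3-acetoxy-9-(tert-butyldimethylsilyloxy)-4,5-dimethyl-10-(triethylsilyloxy)-cis-decal-7-en-6-one, via trimethylsilyl enol ether 18 (not isolated)
Conditions: Me3SiOTf, Et3N, CH2Cl2, 0 °C; evaporate; Pd(OAc)2 (1.1 equiv), MeCN, rt
Reagents that add atoms: none
Why: Soft enolisation of the C6 ketone can only run toward C7 because C5 is quaternary and leaves the acetate alone, and the silyl enol ether is dehydrogenated by Pd(OAc)2 through an oxa-π-allyl palladium species and β-hydride elimination (Saegusa–Ito oxidation).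

Step 13
Reactants: 19 (3S,4R,5R,9R,10R)-3-acetoxy-9-(tert-butyldimethylsilyloxy)-4,5-dimethyl-10-(triethylsilyloxy)-cis-decal-7-en-6-one
Product: 20 (3S,4R,5R,7R,8S,9R,10R)-3-acetoxy-9-(tert-butyldimethylsilyloxy)-7,8-epoxy-4,5-dimethyl-10-(triethylsilyloxy)-cis-decalin-6-one
Conditions: t-BuOOH (in decane), benzyltrimethylammonium hydroxide (cat.), THF, 0 °C
Reagents that add atoms: tert-butyl hydroperoxide, CC(C)(C)OO
Why: In this Weitz–Scheffer nucleophilic epoxidation the hydroperoxide anion should add to C8 of the enone anti to the C9 silyloxy group and the enolate closes onto oxygen, and either epoxide epimer would serve because C8 is oxidised to a ketone later.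

Step 14
Reactants: 20 (3S,4R,5R,7R,8S,9R,10R)-3-acetoxy-9-(tert-butyldimethylsilyloxy)-7,8-epoxy-4,5-dimethyl-10-(triethylsilyloxy)-cis-decalin-6-one
Product: 22 (3S,4R,5R,8S,9R,10R)-3-acetoxy-9-(tert-butyldimethylsilyloxy)-8-hydroxy-4,5-dimethyl-10-(triethylsilyloxy)-cis-decal-6-ene, via epoxy hydrazone 21 (not isolated)
Conditions: N2H4·H2O, AcOH (cat.), MeOH, 0 °C to rt
Reagents that add atoms: none
Why: In the Wharton transposition the epoxy hydrazone opens to a vinyl diazene that loses dinitrogen, which moves the double bond to C6–C7 and leaves the oxygen on C8 with its configuration retained.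

Step 15
Reactants: 22 (3S,4R,5R,8S,9R,10R)-3-acetoxy-9-(tert-butyldimethylsilyloxy)-8-hydroxy-4,5-dimethyl-10-(triethylsilyloxy)-cis-decal-6-ene
Product: 23 (3S,4R,5R,9S,10R)-3-acetoxy-9-(tert-butyldimethylsilyloxy)-4,5-dimethyl-10-(triethylsilyloxy)-cis-decal-6-en-8-one
Conditions: Dess–Martin periodinane, NaHCO3, CH2Cl2, rt
Reagents that add atoms: none
Why: Dess–Martin oxidation of the secondary allylic alcohol under buffered neutral conditions gives the 6-en-8-one and spares the acetate and both silyl ethers.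

Step 16
Reactants: 23 (3S,4R,5R,9S,10R)-3-acetoxy-9-(tert-butyldimethylsilyloxy)-4,5-dimethyl-10-(triethylsilyloxy)-cis-decal-6-en-8-one
Product: 24 (3S,4R,5R,9S,10R)-3-acetoxy-9,10-dihydroxy-4,5-dimethyl-cis-decal-6-en-8-one
Conditions: HF·pyridine, THF, 0 °C to rt
Reagents that add atoms: none
Why: Fluoride cleaves the secondary TBS and the tertiary triethylsilyl ether under acidic conditions, which spare the acetate and avoid base-induced retro-aldol cleavage of the β-hydroxy ketone.

Step 17
Reactants: 24 (3S,4R,5R,9S,10R)-3-acetoxy-9,10-dihydroxy-4,5-dimethyl-cis-decal-6-en-8-one; 25 angelic acid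
Product: 27 (3S,4R,5R,9S,10R)-3-acetoxy-9-angeloyloxy-10-hydroxy-4,5-dimethyl-cis-decal-6-en-8-one, via mixed anhydride 26 (not isolated)
Conditions: 2,4,6-trichlorobenzoyl chloride, Et3N, toluene, rt; then 24, 60 °C
Reagents that add atoms: none
Why: Yamaguchi-type esterification through the mixed anhydride should acylate only the secondary C9 hydroxyl (the tertiary C10 hydroxyl is inert) at the angeloyl carbonyl, the less hindered of the two anhydride carbonyls, under amine-only conditions that preserve the (Z)-geometry of the angelate.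

Step 18
Reactants: 27 (3S,4R,5R,9S,10R)-3-acetoxy-9-angeloyloxy-10-hydroxy-4,5-dimethyl-cis-decal-6-en-8-one
Product: 28 (3S,4R,5S,9S,10R)-3-acetoxy-9-angeloyloxy-10-hydroxy-7-iodo-4,5-dimethyl-cis-decal-6-en-8-one
Conditions: I2, pyridine, CH2Cl2, rt
Reagents that add atoms: iodine, [I][I]
Why: Pyridine-promoted α-iodination of the enone (conjugate addition of pyridine, iodination of the enolate, elimination) places iodine on C7, the only vinylic α-position, and does not touch the electron-poor trisubstituted angelate alkene.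

Step 19
Reactants: 28 (3S,4R,5S,9S,10R)-3-acetoxy-9-angeloyloxy-10-hydroxy-7-iodo-4,5-dimethyl-cis-decal-6-en-8-one; 29 tributyl(1-ethoxyvinyl)stannane
Product: 31 (3S,4R,5R,9S,10R)-3-acetoxy-7-acetyl-9-angeloyloxy-10-hydroxy-4,5-dimethyl-cis-decal-6-en-8-one, via ethoxyvinyl enone 30 (not isolated)
Conditions: Pd(PPh3)4 (5 mol %), copper iodide CuI (10 mol %), DMF, 50 °C; then 1 M HCl, THF, 0 °C
Reagents that add atoms: water, O
Why: Stille coupling of the α-iodoenone with the 1-ethoxyvinylstannane followed by mild acid hydrolysis of the enol ether unmasks the C7 acetyl group as the last operation, so the doubly activated alkene is never exposed to base.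

Compound list
1 | D-glutamic acid | N[C@H](CCC(=O)O)C(=O)O | starting material
2 | (R)-5-oxotetrahydrofuran-2-carboxylic acid | OC(=O)[C@H]1CCC(=O)O1 | intermediate
3 | (R)-5-(imidazol-1-ylcarbonyl)dihydrofuran-2(3H)-one (acyl imidazolide of 2) | O=C([C@H]1CCC(=O)O1)n1ccnc1 | intermediate
4 | (R)-N-methoxy-N-methyl-5-oxotetrahydrofuran-2-carboxamide | CON(C)C(=O)[C@H]1CCC(=O)O1 | intermediate
5 | (R)-2-hydroxy-N-methoxy-N-methyl-5-(morpholin-4-yl)-5-oxopentanamide | CON(C)C(=O)[C@H](O)CCC(=O)N1CCOCC1 | intermediate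
6 | (R)-2-(tert-butyldimethylsilyloxy)-N-methoxy-N-methyl-5-(morpholin-4-yl)-5-oxopentanamide | CON(C)C(=O)[C@H](O[Si](C)(C)C(C)(C)C)CCC(=O)N1CCOCC1 | intermediate
7 | allylmagnesium bromide | C=CC[Mg]Br | starting material
8 | (R)-4-(tert-butyldimethylsilyloxy)-1-(morpholin-4-yl)oct-7-ene-1,5-dione | C=CCC(=O)[C@H](O[Si](C)(C)C(C)(C)C)CCC(=O)N1CCOCC1 | intermediate
9 | (4R,5Z)-4-(tert-butyldimethylsilyloxy)-1-(morpholin-4-yl)-5-(triethylsilyloxy)octa-5,7-dien-1-one | C=C/C=C(O[Si](CC)(CC)CC)/[C@H](O[Si](C)(C)C(C)(C)C)CCC(=O)N1CCOCC1 | intermediate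
10 | (E)-2-bromobut-2-ene | C/C=C(\C)Br | starting material
11 | but-2-en-2-yllithium with the geometry of 10 retained (methyl groups cis) | C/C=C(\C)[Li] | intermediate
12 | (2E,7R,8Z)-7-(tert-butyldimethylsilyloxy)-3-methyl-8-(triethylsilyloxy)undeca-2,8,10-trien-4-one (Diels–Alder precursor) | C/C=C(\C)C(=O)CC[C@@H](O[Si](C)(C)C(C)(C)C)/C(O[Si](CC)(CC)CC)=C/C=C | intermediate
13 | (4S,5R,9R,10R)-9-(tert-butyldimethylsilyloxy)-4,5-dimethyl-10-(triethylsilyloxy)-cis-decal-1-en-6-one (4β,5β-dimethyl, 10β-silyloxy, 9α-silyloxy) | CC(C)(C)[Si](C)(C)O[C@@H]1CCC(=O)[C@]2(C)[C@@H](C)CC=C[C@]12O[Si](CC)(CC)CC | intermediate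
14 | (4R,5R,9R,10R)-9-(tert-butyldimethylsilyloxy)-4,5-dimethyl-10-(triethylsilyloxy)-cis-decal-1-ene-3,6-dione | CC(C)(C)[Si](C)(C)O[C@@H]1CCC(=O)[C@]2(C)[C@@H](C)C(=O)C=C[C@]12O[Si](CC)(CC)CC | intermediate
15 | (4R,5R,9R,10R)-9-(tert-butyldimethylsilyloxy)-4,5-dimethyl-10-(triethylsilyloxy)-cis-decalin-3,6-dione | CC(C)(C)[Si](C)(C)O[C@@H]1CCC(=O)[C@]2(C)[C@@H](C)C(=O)CC[C@]12O[Si](CC)(CC)CC | intermediate
16 | lithium 3β-alkoxide of the 3-hydroxy-6-ketone (3S) | CC(C)(C)[Si](C)(C)O[C@@H]1CCC(=O)[C@]2(C)[C@@H](C)[C@@H](O[Li])CC[C@]12O[Si](CC)(CC)CC | intermediate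
17 | (3S,4R,5R,9R,10R)-3-acetoxy-9-(tert-butyldimethylsilyloxy)-4,5-dimethyl-10-(triethylsilyloxy)-cis-decalin-6-one | CC(C)(C)[Si](C)(C)O[C@@H]1CCC(=O)[C@]2(C)[C@@H](C)[C@@H](OC(C)=O)CC[C@]12O[Si](CC)(CC)CC | intermediate
18 | 6-(trimethylsilyloxy)-6-ene derived from 17 (C6=C7 silyl enol ether) | CC(C)(C)[Si](C)(C)O[C@@H]1CC=C(O[Si](C)(C)C)[C@]2(C)[C@@H](C)[C@@H](OC(C)=O)CC[C@]12O[Si](CC)(CC)CC | intermediate
19 | (3S,4R,5R,9R,10R)-3-acetoxy-9-(tert-butyldimethylsilyloxy)-4,5-dimethyl-10-(triethylsilyloxy)-cis-decal-7-en-6-one | CC(C)(C)[Si](C)(C)O[C@@H]1C=CC(=O)[C@]2(C)[C@@H](C)[C@@H](OC(C)=O)CC[C@]12O[Si](CC)(CC)CC | intermediate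
20 | (3S,4R,5R,7R,8S,9R,10R)-3-acetoxy-9-(tert-butyldimethylsilyloxy)-7,8-epoxy-4,5-dimethyl-10-(triethylsilyloxy)-cis-decalin-6-one (7β,8β-epoxide) | CC(C)(C)[Si](C)(C)O[C@@H]1[C@H]3O[C@H]3C(=O)[C@]2(C)[C@@H](C)[C@@H](OC(C)=O)CC[C@]12O[Si](CC)(CC)CC | intermediate
21 | C6 hydrazone of epoxy ketone 20 | CC(C)(C)[Si](C)(C)O[C@@H]1[C@H]3O[C@H]3C(=NN)[C@]2(C)[C@@H](C)[C@@H](OC(C)=O)CC[C@]12O[Si](CC)(CC)CC | intermediate
22 | (3S,4R,5R,8S,9R,10R)-3-acetoxy-9-(tert-butyldimethylsilyloxy)-8-hydroxy-4,5-dimethyl-10-(triethylsilyloxy)-cis-decal-6-ene | CC(C)(C)[Si](C)(C)O[C@@H]1[C@@H](O)C=C[C@]2(C)[C@@H](C)[C@@H](OC(C)=O)CC[C@]12O[Si](CC)(CC)CC | intermediate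
23 | (3S,4R,5R,9S,10R)-3-acetoxy-9-(tert-butyldimethylsilyloxy)-4,5-dimethyl-10-(triethylsilyloxy)-cis-decal-6-en-8-one | CC(C)(C)[Si](C)(C)O[C@@H]1C(=O)C=C[C@]2(C)[C@@H](C)[C@@H](OC(C)=O)CC[C@]12O[Si](CC)(CC)CC | intermediate
24 | (3S,4R,5R,9S,10R)-3-acetoxy-9,10-dihydroxy-4,5-dimethyl-cis-decal-6-en-8-one | O[C@@H]1C(=O)C=C[C@]2(C)[C@@H](C)[C@@H](OC(C)=O)CC[C@]12O | intermediate
25 | angelic acid, (Z)-2-methylbut-2-enoic acid | C/C=C(/C)C(=O)O | starting material
26 | angelic 2,4,6-trichlorobenzoic anhydride | C/C=C(/C)C(=O)OC(=O)c1c(Cl)cc(Cl)cc1Cl | intermediate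
27 | (3S,4R,5R,9S,10R)-3-acetoxy-9-angeloyloxy-10-hydroxy-4,5-dimethyl-cis-decal-6-en-8-one | C/C=C(/C)C(=O)O[C@@H]1C(=O)C=C[C@]2(C)[C@@H](C)[C@@H](OC(C)=O)CC[C@]12O | intermediate
28 | (3S,4R,5S,9S,10R)-3-acetoxy-9-angeloyloxy-10-hydroxy-7-iodo-4,5-dimethyl-cis-decal-6-en-8-one | C/C=C(/C)C(=O)O[C@@H]1C(=O)C(I)=C[C@]2(C)[C@@H](C)[C@@H](OC(C)=O)CC[C@]12O | intermediate
29 | tributyl(1-ethoxyvinyl)stannane | CCCC[Sn](CCCC)(CCCC)C(=C)OCC | starting material
30 | 7-(1-ethoxyvinyl) analogue of 27 | C/C=C(/C)C(=O)O[C@@H]1C(=O)C(C(=C)OCC)=C[C@]2(C)[C@@H](C)[C@@H](OC(C)=O)CC[C@]12O | intermediate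
31 | (3S,4R,5R,9S,10R)-3-acetoxy-7-acetyl-9-angeloyloxy-10-hydroxy-4,5-dimethyl-cis-decal-6-en-8-one (CNP0196241.1) | C/C=C(/C)C(=O)O[C@@H]1C(=O)C(C(C)=O)=C[C@]2(C)[C@@H](C)[C@@H](OC(C)=O)CC[C@]12O | target

Total step count: 19. Longest linear sequence: 19 steps (1 to 31); compounds 7, 10, 25 and 29 are purchased and used directly.

Steps most likely to fail

Step 8. The aluminium Lewis acid may strip the triethylsilyl group from the dienol ether before cycloaddition, or the exo mode may compete and erode the cis ring fusion. The fallback leaves the route at 12 and rejoins it at 13; it abandons the silyl dienol ether and carries the diene oxygen as an allyl carbonate, which tolerates stronger Lewis acids and prolonged heating. Buffered fluoride (Bu4NF, AcOH, THF, −78 °C) would protonate the dienolate at C1 to give the β,γ-unsaturated diketone (2E,7R)-7-(tert-butyldimethylsilyloxy)-3-methylundeca-2,10-diene-4,8-dione F1. Deprotonation at the doubly activated C1 with NaN(SiMe3)2 and O-acylation with allyl chloroformate would give the (Z)-dienyl allyl carbonate F2. Its intramolecular Diels–Alder reaction, run with EtAlCl2 or in toluene at 170 °C, would give the 10-allyloxycarbonyloxy adduct F3. Pd(PPh3)4 with morpholine would remove the allyloxycarbonyl group to give the 10-hydroxy ketone F4, and Et3SiOTf with 2,6-lutidine would return 13.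

Step 11. Hydride may add to the wrong face of the C3 carbonyl, or the C6 ketone may be reduced in competition. The fallback leaves the route at 14 and rejoins it at 17; it replaces substrate control by reagent control at the enone stage. Corey–Bakshi–Shibata reduction of the conjugated C3 ketone of 14 (BH3·SMe2 with the oxazaborolidine antipode that delivers hydride to the α-face) would give the 3β-allylic alcohol F5. Acetylation (Ac2O, pyridine) would give the allylic acetate F6, and hydrogenation of C1=C2 over Rh/Al2O3, which avoids allylic C–O hydrogenolysis, would give 17.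

Step 14. Hydrazone formation at the neopentylic C6 carbonyl may be slow, which would give time for hydrazinolysis of the C3 acetate or for migration of the C9 silyl group to the new C8 hydroxyl. The fallback leaves the route at 17 and rejoins it at 23; it replaces the epoxide–hydrazine transposition by deoxygenation and allylic oxidation. KN(SiMe3)2 and N-phenylbis(trifluoromethanesulfonimide) would give the C6 enol triflate F7. Reduction with Pd(OAc)2, PPh3, Bu3N and formic acid would give the 6-ene F8. Allylic oxidation as in step 9 (Rh2(cap)4, t-BuOOH), in which C8 carries the only allylic hydrogens, would give 23.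

Further compounds
F1 | step 8 | (2E,7R)-7-(tert-butyldimethylsilyloxy)-3-methylundeca-2,10-diene-4,8-dione | C=CCC(=O)[C@H](O[Si](C)(C)C(C)(C)C)CCC(=O)/C(C)=C/C
F2 | step 8 | allyl (2E,7R,8Z)-7-(tert-butyldimethylsilyloxy)-3-methyl-4-oxoundeca-2,8,10-trien-8-yl carbonate | C=C/C=C(OC(=O)OCC=C)/[C@H](O[Si](C)(C)C(C)(C)C)CCC(=O)/C(C)=C/C
F3 | step 8 | (4S,5R,9R,10R)-10-(allyloxycarbonyloxy)-9-(tert-butyldimethylsilyloxy)-4,5-dimethyl-cis-decal-1-en-6-one | CC(C)(C)[Si](C)(C)O[C@@H]1CCC(=O)[C@]2(C)[C@@H](C)CC=C[C@]12OC(=O)OCC=C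
F4 | step 8 | (4S,5R,9R,10R)-9-(tert-butyldimethylsilyloxy)-10-hydroxy-4,5-dimethyl-cis-decal-1-en-6-one | CC(C)(C)[Si](C)(C)O[C@@H]1CCC(=O)[C@]2(C)[C@@H](C)CC=C[C@]12O
F5 | step 11 | (3S,4R,5R,9R,10R)-9-(tert-butyldimethylsilyloxy)-3-hydroxy-4,5-dimethyl-10-(triethylsilyloxy)-cis-decal-1-en-6-one | CC(C)(C)[Si](C)(C)O[C@@H]1CCC(=O)[C@]2(C)[C@@H](C)[C@@H](O)C=C[C@]12O[Si](CC)(CC)CC
F6 | step 11 | (3S,4R,5R,9R,10R)-3-acetoxy-9-(tert-butyldimethylsilyloxy)-4,5-dimethyl-10-(triethylsilyloxy)-cis-decal-1-en-6-one | CC(C)(C)[Si](C)(C)O[C@@H]1CCC(=O)[C@]2(C)[C@@H](C)[C@@H](OC(C)=O)C=C[C@]12O[Si](CC)(CC)CC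
F7 | step 14 | (3S,4R,5R,9R,10R)-3-acetoxy-9-(tert-butyldimethylsilyloxy)-4,5-dimethyl-10-(triethylsilyloxy)-cis-decal-6-en-6-yl trifluoromethanesulfonate | CC(C)(C)[Si](C)(C)O[C@@H]1CC=C(OS(=O)(=O)C(F)(F)F)[C@]2(C)[C@@H](C)[C@@H](OC(C)=O)CC[C@]12O[Si](CC)(CC)CC
F8 | step 14 | (3S,4R,5R,9R,10R)-3-acetoxy-9-(tert-butyldimethylsilyloxy)-4,5-dimethyl-10-(triethylsilyloxy)-cis-decal-6-ene | CC(C)(C)[Si](C)(C)O[C@@H]1CC=C[C@]2(C)[C@@H](C)[C@@H](OC(C)=O)CC[C@]12O[Si](CC)(CC)CC
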